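**Retrosynthetic overview**
1. Numbering: ring A (five-membered) = C1 (quaternary, methyl), C2, C3, C4 (OH, isopropyl), C5 (H); ring B (seven-membered) = C1, C5, C6 (ester oxygen), C7, C8 (methyl)=C9, C10.
2. The C6–O ester bond is made last (diol + O-acetyl p-coumaric acid); the isopropyl group on C4 comes from addition to a ring A ketone.
3. Ring A is closed last, at C3–C4, by intramolecular alkene hydroacylation. The enabling feature is the 4-pentenal hidden in ring A: C4 as a formyl group on C5, and C2=C3 as a vinyl group on the neighbouring quaternary C1, trans-vicinal on ring B. The trans A/B fusion is therefore carried into the closure, not made by it.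
4. Ring B is formed first, by ring-closing metathesis to C8=C9 (allyl on C1 with 2-methylallyl on C6).
5. C5 and the quaternary C1 are set in one [3,3] step, a chelate-controlled dianionic Ireland–Claisen rearrangement, with C6 taken from the chiral pool.

Key step: step 10

Remark: pent-1-en-4-yne, ethyl (3R)-4-chloro-3-hydroxybutanoate and (E)-4-acetoxycinnamic acid are taken as commercial; the chelated dianion in step 5 is assumed to rearrange through a chair transition state on the face anti to the C6 side chain, as such dianions do in alkylation.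

**Route**

Step 1
Reactants: 1 ethyl (3R)-4-chloro-3-hydroxybutanoate
Product: 2 ethyl 2-[(2R)-oxiran-2-yl]acetate
Conditions: Ag2O, 4 Å MS, DME, 60 °C, dark
Reagents that add atoms: none
Why: Silver-assisted intramolecular Williamson etherification closes the epoxide without base, which avoids β-elimination of the epoxy ester; the stereocentre is not touched.

Step 2
Reactants: 2 ethyl 2-[(2R)-oxiran-2-yl]acetate
Product: 3 ethyl (3S)-3-hydroxy-5-methylhex-5-enoate
Conditions: isopropenylmagnesium bromide, CuBr·SMe2 (10 mol%), THF, −40 °C; aq. NH4Cl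
Reagents that add atoms: isopropenylmagnesium bromide, CC(=C)[Mg]Br
Why: Copper-catalysed SN2 opening of the epoxide at its terminal carbon should outrun attack on the ester at low temperature; the carbinol centre keeps its geometry (the descriptor changes only because the priorities change).

Step 3
Reactants: 4 pent-1-en-4-yne
Product: 7 (2E)-3-methylhexa-2,5-dien-1-ol, via alkenylalane 5 (not isolated), via lithium alanate 6 (not isolated)
Conditions: AlMe3, Cp2ZrCl2 (20 mol%), CH2Cl2, 0 to 25 °C; then n-BuLi, THF, −78 °C; (CH2O)n, −78 to 25 °C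
Reagents that add atoms: trimethylaluminium, C[Al](C)C; paraformaldehyde (as formaldehyde), C=O
Why: Zirconium-catalysed syn carboalumination of the alkyne places methyl on the internal carbon and fixes the E geometry, and hydroxymethylation of the alanate proceeds with retention.

Step 4
Reactants: 3 ethyl (3S)-3-hydroxy-5-methylhex-5-enoate; 7 (2E)-3-methylhexa-2,5-dien-1-ol
Product: 8 (2E)-3-methylhexa-2,5-dien-1-yl (3S)-3-hydroxy-5-methylhex-5-enoate
Conditions: Ti(OEt)4 (10 mol%), 7 (1.5 equiv), toluene, 100 °C, removal of EtOH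
Reagents that add atoms: none
Why: Titanate-catalysed transesterification is neutral and tolerates the free β-hydroxyl and the allylic alcohol; no stereocentre is involved.

Step 5
Reactants: 8 (2E)-3-methylhexa-2,5-dien-1-yl (3S)-3-hydroxy-5-methylhex-5-enoate
Product: 10 (2S,3S)-3-hydroxy-5-methyl-2-[(3S)-3-methylhexa-1,5-dien-3-yl]hex-5-enoic acid, via dilithium enolate alkoxide 9 (not isolated)
Conditions: LDA (2.3 equiv), THF, −78 °C; then 25 to 60 °C; aq. HCl
Reagents that add atoms: none
Why: In this dianionic Ireland–Claisen [3,3] rearrangement the lithium chelate fixes the enolate geometry (C6 chain cis to the enolate oxygen) and directs the allyl unit to the face anti to the 2-methylallyl group on C6 (as in Fráter–Seebach alkylation), and the chair transition state with the E-alkene places the C1 methyl axial, which sets C5 and the quaternary C1 in the relative configuration that becomes the trans ring fusion.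

Step 6
Reactants: 10 (2S,3S)-3-hydroxy-5-methyl-2-[(3S)-3-methylhexa-1,5-dien-3-yl]hex-5-enoic acid
Product: 11 (2S,3S)-3-hydroxy-N-methoxy-N,5-dimethyl-2-[(3S)-3-methylhexa-1,5-dien-3-yl]hex-5-enamide
Conditions: MeNH(OMe)·HCl, EDC·HCl, HOBt (cat.), N-methylmorpholine, CH2Cl2, 0 to 25 °C
Reagents that add atoms: N,O-dimethylhydroxylamine hydrochloride, CNOC.Cl
Why: Carbodiimide amide coupling gives the Weinreb amide, which later stops cleanly at the aldehyde stage; the α-centre C5 is not enolized under these conditions.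

Step 7
Reactants: 11 (2S,3S)-3-hydroxy-N-methoxy-N,5-dimethyl-2-[(3S)-3-methylhexa-1,5-dien-3-yl]hex-5-enamide
Product: 12 (2S,3S)-3-[(tert-butyldimethylsilyl)oxy]-N-methoxy-N,5-dimethyl-2-[(3S)-3-methylhexa-1,5-dien-3-yl]hex-5-enamide
Conditions: TBSOTf, 2,6-lutidine, CH2Cl2, −78 to 0 °C
Reagents that add atoms: tert-butyldimethylsilyl triflate, CC(C)(C)[Si](C)(C)OS(=O)(=O)C(F)(F)F
Why: Silylation with the silyl triflate protects the hindered secondary C6 hydroxyl so that the later aldehyde cannot undergo retro-aldol cleavage or elimination.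

Step 8
Reactants: 12 (2S,3S)-3-[(tert-butyldimethylsilyl)oxy]-N-methoxy-N,5-dimethyl-2-[(3S)-3-methylhexa-1,5-dien-3-yl]hex-5-enamide
Product: 13 (1S,2S,7S)-7-[(tert-butyldimethylsilyl)oxy]-2-ethenyl-N-methoxy-N,2,5-trimethylcyclohept-4-ene-1-carboxamide
Conditions: second-generation Grubbs catalyst (5 mol%), CH2Cl2 (0.005 M), 40 °C
Reagents that add atoms: none
Why: In this ring-closing metathesis the catalyst should load on the unhindered allyl group, from which the only possible closure is the seven-membered ring onto the 1,1-disubstituted alkene, while the neopentylic vinyl group on the quaternary carbon is a poor metathesis partner; no stereocentre is touched.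

Step 9
Reactants: 13 (1S,2S,7S)-7-[(tert-butyldimethylsilyl)oxy]-2-ethenyl-N-methoxy-N,2,5-trimethylcyclohept-4-ene-1-carboxamide
Product: 14 (1S,2S,7S)-7-[(tert-butyldimethylsilyl)oxy]-2-ethenyl-2,5-dimethylcyclohept-4-ene-1-carbaldehyde
Conditions: DIBAL-H, THF, −78 °C; Rochelle salt work-up
Reagents that add atoms: none
Why: Hydride reduction of the Weinreb amide stops at the chelated tetrahedral intermediate and gives the aldehyde on work-up; at −78 °C the α-centre C5 should not epimerize.

Step 10
Reactants: 14 (1S,2S,7S)-7-[(tert-butyldimethylsilyl)oxy]-2-ethenyl-2,5-dimethylcyclohept-4-ene-1-carbaldehyde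
Product: 15 (3aR,8S,8aS)-8-[(tert-butyldimethylsilyl)oxy]-3a,6-dimethyl-3,3a,4,7,8,8a-hexahydroazulen-1(2H)-one
Conditions: [Rh(dppe)(acetone)2]BF4 (5 mol%; from [Rh(nbd)(dppe)]BF4 and H2, then Ar purge), acetone/CH2Cl2, 25 °C
Reagents that add atoms: none
Why: Oxidative addition of the formyl C–H bond to the cationic monovalent rhodium centre gives an acyl rhodium hydride, the vinyl group inserts into Rh–H with hydride going to C2 to give a six-membered acyl–alkyl rhodacycle, and C–C reductive elimination forms C3–C4. The closest known reaction type is the rhodium-diphosphine-catalysed intramolecular hydroacylation of 4-pentenals to cyclopentanones, which tolerates a substituent at C2 and a quaternary C3 of the pentenal (here C5 and C1). Ring A is closed as a five-membered ring in which both alkene carbons end up inside the ring (endo with respect to the alkene, through the six-membered metallacycle), with no bond made at a fusion atom. No new stereocentre is formed: C1, C5 and C6 are carried through unchanged because the acyl metal does not enolize C5, so the trans fusion rests on step 5 and is geometrically accessible since formyl and vinyl are gauche on the flexible ring B. The step needs selectivity for the vinyl group over the C8=C9 alkene and for insertion over decarbonylation: only the vinyl group stands in a 4-pentenal relationship to the formyl group, and the geminal substitution at C1 (Thorpe–Ingold effect) together with the chelating diphosphine should favour insertion over CO loss.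

Step 11
Reactants: 15 (3aR,8S,8aS)-8-[(tert-butyldimethylsilyl)oxy]-3a,6-dimethyl-3,3a,4,7,8,8a-hexahydroazulen-1(2H)-one
Product: 16 (3R,3aS,4S,8aR)-4-[(tert-butyldimethylsilyl)oxy]-6,8a-dimethyl-3-(propan-2-yl)-1,2,3,3a,4,5,8,8a-octahydroazulen-3-ol
Conditions: anhydrous CeCl3, i-PrMgCl, THF, −78 to −40 °C
Reagents that add atoms: isopropylmagnesium chloride, CC(C)[Mg]Cl
Why: 1,2-Addition of the weakly basic organocerium reagent (which suppresses enolization and β-elimination of the silyloxy group) should occur on the α face, anti to the syn-axial angular methyl on C1 and to C6 on the adjacent C5, which sets C4 with the hydroxyl β and the isopropyl α.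

Step 12
Reactants: 16 (3R,3aS,4S,8aR)-4-[(tert-butyldimethylsilyl)oxy]-6,8a-dimethyl-3-(propan-2-yl)-1,2,3,3a,4,5,8,8a-octahydroazulen-3-ol
Product: 17 (3R,3aS,4S,8aR)-6,8a-dimethyl-3-(propan-2-yl)-1,2,3,3a,4,5,8,8a-octahydroazulene-3,4-diol (jaeschkeanadiol)
Conditions: TBAF, THF, 25 to 50 °C
Reagents that add atoms: none
Why: Fluoride-mediated desilylation frees the secondary C6 hydroxyl; no stereocentre is affected.

Step 13
Reactants: 17 jaeschkeanadiol; 18 (2E)-3-[4-(acetyloxy)phenyl]prop-2-enoic acid
Product: 19 (3R,3aS,4S,8aR)-3-hydroxy-6,8a-dimethyl-3-(propan-2-yl)-1,2,3,3a,4,5,8,8a-octahydroazulen-4-yl (2E)-3-[4-(acetyloxy)phenyl]prop-2-enoate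
Conditions: EDC·HCl, DMAP (cat.), CH2Cl2, 25 °C
Reagents that add atoms: none
Why: In this Steglich esterification only the secondary C6 hydroxyl should be acylated, the tertiary C4 hydroxyl being inert, and the E geometry of the acid is kept.

Step 14
Reactants: 19 (3R,3aS,4S,8aR)-3-hydroxy-6,8a-dimethyl-3-(propan-2-yl)-1,2,3,3a,4,5,8,8a-octahydroazulen-4-yl (2E)-3-[4-(acetyloxy)phenyl]prop-2-enoate
Product: 20 (3R,3aS,4S,8aR)-3-hydroxy-6,8a-dimethyl-3-(propan-2-yl)-1,2,3,3a,4,5,8,8a-octahydroazulen-4-yl (2E)-3-(4-hydroxyphenyl)prop-2-enoate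
Conditions: K2CO3 (cat.), MeOH, 0 °C
Reagents that add atoms: none
Why: Base-catalysed methanolysis cleaves the aryl acetate, which is far more reactive than the hindered secondary alkyl cinnamate, and liberates the phenol of the target.

**Compound list**
1 | ethyl (3R)-4-chloro-3-hydroxybutanoate | CCOC(=O)C[C@@H](O)CCl | starting material
2 | ethyl 2-[(2R)-oxiran-2-yl]acetate | CCOC(=O)C[C@@H]1CO1 | intermediate
3 | ethyl (3S)-3-hydroxy-5-methylhex-5-enoate | CCOC(=O)C[C@@H](O)CC(C)=C | intermediate
4 | pent-1-en-4-yne | C=CCC#C | starting material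
5 | dimethyl[(1E)-2-methylpenta-1,4-dien-1-yl]alumane (alkenylalane) | C=CC/C(C)=C/[Al](C)C | intermediate
6 | lithium butyl(dimethyl)[(1E)-2-methylpenta-1,4-dien-1-yl]aluminate (lithium alanate) | [Li+].CCCC[Al-](C)(C)/C=C(\C)CC=C | intermediate
7 | (2E)-3-methylhexa-2,5-dien-1-ol | C=CC/C(C)=C/CO | intermediate
8 | (2E)-3-methylhexa-2,5-dien-1-yl (3S)-3-hydroxy-5-methylhex-5-enoate | C=CC/C(C)=C/COC(=O)C[C@@H](O)CC(C)=C | intermediate
9 | dilithium enolate alkoxide of 8 (enolate oxygen cis to the C6 chain) | C=CC/C(C)=C/CO/C(O[Li])=C/[C@@H](O[Li])CC(C)=C | intermediate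
10 | (2S,3S)-3-hydroxy-5-methyl-2-[(3S)-3-methylhexa-1,5-dien-3-yl]hex-5-enoic acid | C=CC[C@@](C)(C=C)[C@H](C(=O)O)[C@@H](O)CC(C)=C | intermediate
11 | (2S,3S)-3-hydroxy-N-methoxy-N,5-dimethyl-2-[(3S)-3-methylhexa-1,5-dien-3-yl]hex-5-enamide | C=CC[C@@](C)(C=C)[C@H](C(=O)N(C)OC)[C@@H](O)CC(C)=C | intermediate
12 | (2S,3S)-3-[(tert-butyldimethylsilyl)oxy]-N-methoxy-N,5-dimethyl-2-[(3S)-3-methylhexa-1,5-dien-3-yl]hex-5-enamide | C=CC[C@@](C)(C=C)[C@H](C(=O)N(C)OC)[C@@H](O[Si](C)(C)C(C)(C)C)CC(C)=C | intermediate
13 | (1S,2S,7S)-7-[(tert-butyldimethylsilyl)oxy]-2-ethenyl-N-methoxy-N,2,5-trimethylcyclohept-4-ene-1-carboxamide | CC1=CC[C@@](C)(C=C)[C@H](C(=O)N(C)OC)[C@@H](O[Si](C)(C)C(C)(C)C)C1 | intermediate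
14 | (1S,2S,7S)-7-[(tert-butyldimethylsilyl)oxy]-2-ethenyl-2,5-dimethylcyclohept-4-ene-1-carbaldehyde | CC1=CC[C@@](C)(C=C)[C@H](C=O)[C@@H](O[Si](C)(C)C(C)(C)C)C1 | intermediate
15 | (3aR,8S,8aS)-8-[(tert-butyldimethylsilyl)oxy]-3a,6-dimethyl-3,3a,4,7,8,8a-hexahydroazulen-1(2H)-one | CC1=CC[C@@]2(C)CCC(=O)[C@@H]2[C@@H](O[Si](C)(C)C(C)(C)C)C1 | intermediate
16 | (3R,3aS,4S,8aR)-4-[(tert-butyldimethylsilyl)oxy]-6,8a-dimethyl-3-(propan-2-yl)-1,2,3,3a,4,5,8,8a-octahydroazulen-3-ol | CC1=CC[C@@]2(C)CC[C@@](O)(C(C)C)[C@@H]2[C@@H](O[Si](C)(C)C(C)(C)C)C1 | intermediate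
17 | (3R,3aS,4S,8aR)-6,8a-dimethyl-3-(propan-2-yl)-1,2,3,3a,4,5,8,8a-octahydroazulene-3,4-diol (jaeschkeanadiol) | CC1=CC[C@@]2(C)CC[C@@](O)(C(C)C)[C@@H]2[C@@H](O)C1 | intermediate
18 | (2E)-3-[4-(acetyloxy)phenyl]prop-2-enoic acid | CC(=O)Oc1ccc(/C=C/C(=O)O)cc1 | starting material
19 | (3R,3aS,4S,8aR)-3-hydroxy-6,8a-dimethyl-3-(propan-2-yl)-1,2,3,3a,4,5,8,8a-octahydroazulen-4-yl (2E)-3-[4-(acetyloxy)phenyl]prop-2-enoate | CC1=CC[C@@]2(C)CC[C@@](O)(C(C)C)[C@@H]2[C@@H](OC(=O)/C=C/c2ccc(OC(C)=O)cc2)C1 | intermediate
20 | (3R,3aS,4S,8aR)-3-hydroxy-6,8a-dimethyl-3-(propan-2-yl)-1,2,3,3a,4,5,8,8a-octahydroazulen-4-yl (2E)-3-(4-hydroxyphenyl)prop-2-enoate | CC1=CC[C@@]2(C)CC[C@@](O)(C(C)C)[C@@H]2[C@@H](OC(=O)/C=C/c2ccc(O)cc2)C1 | target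

**Step count**
Total step count: 14. Longest linear sequence: 13 steps (steps 1, 2 and 4 to 14; step 3 is the side branch to the dienol).

**Steps most likely to fail**

Step 5. The [3,3] shift of the lithium dianion may be slow at the trisubstituted allyl terminus, so that on warming retro-aldol cleavage of the alkoxide and loss of the chair and facial preference take over.

Step 10. Insertion of the hindered neopentylic vinyl group into the rhodium hydride may be slower than decarbonylation of the acyl rhodium hydride, with loss of the formyl carbon. The fallback closes the same C3–C4 bond by an anionic acyl substitution and sets out from compound 13. Hydroboration of the vinyl group with 9-BBN (THF, then NaBO3) would give (1S,2S,7S)-7-[(tert-butyldimethylsilyl)oxy]-2-(2-hydroxyethyl)-N-methoxy-N,2,5-trimethylcyclohept-4-ene-1-carboxamide F1; the terminal alkene should react well before the trisubstituted ring alkene. Iodination (I2, PPh3, imidazole, CH2Cl2) would give (1S,2S,7S)-7-[(tert-butyldimethylsilyl)oxy]-2-(2-iodoethyl)-N-methoxy-N,2,5-trimethylcyclohept-4-ene-1-carboxamide F2. Iodine–lithium exchange (t-BuLi, Et2O/pentane, −78 °C) would then let the primary alkyllithium attack the Weinreb amide intramolecularly, which brings the route back at compound 15.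

Step 11. Reduction of the hindered ketone by β-hydride transfer from the isopropyl reagent, and enolization toward C3 or C5, may outrun addition. The fallback uses an sp2 nucleophile without β-hydrogens and sets out from compound 15. Addition of prop-1-en-2-ylmagnesium bromide with anhydrous CeCl3 (THF, −78 °C) would give (3S,3aS,4S,8aR)-4-[(tert-butyldimethylsilyl)oxy]-6,8a-dimethyl-3-(prop-1-en-2-yl)-1,2,3,3a,4,5,8,8a-octahydroazulen-3-ol F3, with the same facial preference. Hydrogenation of the 1,1-disubstituted alkene (H2, RhCl(PPh3)3, benzene, 25 °C), which should leave the trisubstituted ring alkene untouched, brings the route back at compound 16.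

**Further compounds**
F1 | step 10 | (1S,2S,7S)-7-[(tert-butyldimethylsilyl)oxy]-2-(2-hydroxyethyl)-N-methoxy-N,2,5-trimethylcyclohept-4-ene-1-carboxamide | CC1=CC[C@@](C)(CCO)[C@H](C(=O)N(C)OC)[C@@H](O[Si](C)(C)C(C)(C)C)C1
F2 | step 10 | (1S,2S,7S)-7-[(tert-butyldimethylsilyl)oxy]-2-(2-iodoethyl)-N-methoxy-N,2,5-trimethylcyclohept-4-ene-1-carboxamide | CC1=CC[C@@](C)(CCI)[C@H](C(=O)N(C)OC)[C@@H](O[Si](C)(C)C(C)(C)C)C1
F3 | step 11 | (3S,3aS,4S,8aR)-4-[(tert-butyldimethylsilyl)oxy]-6,8a-dimethyl-3-(prop-1-en-2-yl)-1,2,3,3a,4,5,8,8a-octahydroazulen-3-ol | CC1=CC[C@@]2(C)CC[C@@](O)(C(C)=C)[C@@H]2[C@@H](O[Si](C)(C)C(C)(C)C)C1
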